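**Retrosynthetic overview**
- The strategy rests on ring C. It is a benzene ring bonded through C1' to furan C2 and oxygenated at C3' and C5'. This meta,meta pattern matches a 1,3-dicarbonyl chain wrapped around C1', so ring C is cut at C1'–C2' and C4'–C5'.
- The cut gives C2'–C3'–C4' as dimethyl 3-oxopentanedioate. C1', C6' and C5' become the two alkyne carbons and the ester carbonyl of a methyl 3-(benzofuran-2-yl)propiolate. The ester groups left on C2' and C4' are later hydrolysed and lost as CO2.
- The alkynoate goes back by Corey–Fuchs homologation to the benzofuran-2-carbaldehyde. Ring B goes back to a salicylaldehyde plus ethyl bromoacetate. The C7 geranyl group goes back to C3-alkylation of 2,4-dihydroxybenzaldehyde.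
- Ring order: A (purchased), B (step 3), C (step 8). The C6 oxygen travels as a MOM ether that is released last.

Key step: step 8

Remark: geranyl stands for (2E)-3,7-dimethylocta-2,6-dien-1-yl. The target has no stereocentre. Its only stereo-element, this E-alkene, is bought with geranyl bromide and meets no reagent able to isomerise it.

Step 1
Reactants: 1 2,4-dihydroxybenzaldehyde; 2 geranyl bromide
Product: 3 3-geranyl-2,4-dihydroxybenzaldehyde
Conditions: KOH, CaCl2·2H2O, MeOH, 0 °C → rt
Reagents that add atoms: none
Why: C-alkylation of an ambident resorcylaldehyde phenoxide in a protic medium, in which methanol and calcium ions tie up the phenoxide oxygens, C3 (ortho to both oxygens) is the most nucleophilic carbon of ring A, and SN2 attack on the primary allylic bromide keeps the E-alkene, while O-ethers and the C5 isomer are removed by chromatography at this cheap first stage.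

Step 2
Reactants: 3 3-geranyl-2,4-dihydroxybenzaldehyde
Product: 4 3-geranyl-2-hydroxy-4-(methoxymethoxy)benzaldehyde
Conditions: MOMCl (1.1 equiv), K2CO3, acetone, 0 °C → rt
Reagents that add atoms: chloromethyl methyl ether (MOMCl), COCCl
Why: Selective Williamson-type O-alkylation, because the C2 hydroxyl is locked in a hydrogen bond to the formyl oxygen and is much less nucleophilic, so one equivalent of MOMCl should cap only the C4 hydroxyl.

Step 3
Reactants: 4 3-geranyl-2-hydroxy-4-(methoxymethoxy)benzaldehyde; 5 ethyl bromoacetate
Product: 7 ethyl 7-geranyl-6-(methoxymethoxy)-1-benzofuran-2-carboxylate, via aryloxyacetate 6 (not isolated)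
Conditions: K2CO3, DMF, 60 °C → 120 °C
Reagents that add atoms: none
Why: Williamson O-alkylation gives 6, whose activated methylene closes on the formyl carbon (intramolecular aldol condensation, 5-exo-trig) and loses water to aromatise ring B, which is the standard salicylaldehyde–haloacetate benzofuran synthesis and leaves the MOM acetal and the alkenes untouched.

Step 4
Reactants: 7 ethyl 7-geranyl-6-(methoxymethoxy)-1-benzofuran-2-carboxylate
Product: 8 [7-geranyl-6-(methoxymethoxy)-1-benzofuran-2-yl]methanol
Conditions: LiAlH4, THF, 0 °C; H2O/aq NaOH work-up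
Reagents that add atoms: none
Why: Standard hydride reduction of an ester to the primary alcohol, to which the benzofuran, the isolated trisubstituted alkenes and the acetal are inert.

Step 5
Reactants: 8 [7-geranyl-6-(methoxymethoxy)-1-benzofuran-2-yl]methanol
Product: 9 7-geranyl-6-(methoxymethoxy)-1-benzofuran-2-carbaldehyde
Conditions: activated MnO2 (excess), CH2Cl2, rt
Reagents that add atoms: none
Why: MnO2 oxidation of a heterobenzylic alcohol is chemoselective, stops at the aldehyde and works under neutral conditions that spare the geranyl chain and the MOM group.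

Step 6
Reactants: 9 7-geranyl-6-(methoxymethoxy)-1-benzofuran-2-carbaldehyde
Product: 10 2-(2,2-dibromoethenyl)-7-geranyl-6-(methoxymethoxy)-1-benzofuran
Conditions: CBr4 (2 equiv), PPh3 (4 equiv), Et3N (buffer), CH2Cl2, 0 °C
Reagents that add atoms: carbon tetrabromide, BrC(Br)(Br)Br
Why: Ramirez dibromo-olefination (first half of the Corey–Fuchs sequence), a Wittig reaction of Ph3P=CBr2 made in the flask with the unhindered aldehyde, with Et3N taking up traces of HBr so that the acetal and the alkenes survive.

Step 7
Reactants: 10 2-(2,2-dibromoethenyl)-7-geranyl-6-(methoxymethoxy)-1-benzofuran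
Product: 12 methyl 3-[7-geranyl-6-(methoxymethoxy)-1-benzofuran-2-yl]prop-2-ynoate, via lithium acetylide 11 (not isolated)
Conditions: n-BuLi (2.2 equiv), THF, −78 °C; ClCO2Me, −78 °C → 0 °C
Reagents that add atoms: methyl chloroformate, COC(=O)Cl
Why: Second half of the Corey–Fuchs sequence, in which Br/Li exchange, alpha-elimination with 1,2-shift (Fritsch–Buttenberg–Wiechell) and deprotonation give acetylide 11, which is C-acylated by the chloroformate, and at −78 °C the exchange far outruns lithiation at C3, at C5 or at the benzylic CH2.

Step 8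
Reactants: 12 methyl 3-[7-geranyl-6-(methoxymethoxy)-1-benzofuran-2-yl]prop-2-ynoate; 13 dimethyl 3-oxopentanedioate
Product: 15 dimethyl 4-[7-geranyl-6-(methoxymethoxy)-1-benzofuran-2-yl]-2,6-dihydroxybenzene-1,3-dicarboxylate, via Michael adduct triester 14 (not isolated)
Conditions: 13 (1.5 equiv), NaH (1.6 equiv), THF, 0 °C → rt; add 12, rt → 65 °C; AcOH, 0 °C
Reagents that add atoms: none
Why: The sodium mono-enolate of 13 adds through one active methylene to the alkyne carbon of 12 that bears the benzofuran, the position made electrophilic by the ester (Michael addition, C1'–C2'), and proton transfer gives the delocalised enolate of 14. The C1'=C6' geometry of 14 equilibrates through this extended enolate, so the isomer with the acrylate ester cis to the keto-diester chain stays available, and because only about one equivalent of base per 13 is used the charge can move to the second active methylene. That carbon attacks the acrylate ester carbonyl and expels methoxide (Dieckmann condensation, C4'–C5'), closing six-membered ring C in a 6-exo-trig mode, and two enolisations turn the cyclohexenedione into the aromatic resorcinol without any oxidant. The closest known reaction type is the Michael addition–Dieckmann benzannulation of the dimethyl 3-oxoglutarate anion with alk-2-ynoates, which gives 2,4-dihydroxyisophthalates. The step needs C-acylation to win over O-acylation to a 2-pyranone and over self-condensation of 13: the doubly activated methylene is the better placed carbon nucleophile, lactone formation is reversible in the presence of the liberated methoxide, and deprotonation of the resorcinol diester is an irreversible sink. No stereocentre is created, and the MOM acetal, ring B and both trisubstituted alkenes are inert to enolate bases.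

Step 9
Reactants: 15 dimethyl 4-[7-geranyl-6-(methoxymethoxy)-1-benzofuran-2-yl]-2,6-dihydroxybenzene-1,3-dicarboxylate
Product: 16 4-[7-geranyl-6-(methoxymethoxy)-1-benzofuran-2-yl]-2,6-dihydroxybenzene-1,3-dicarboxylic acid
Conditions: 4 M KOH, MeOH–H2O, reflux, Ar; cold 1 M HCl to pH 3, EtOAc extraction
Reagents that add atoms: potassium hydroxide, [K+].[OH-]
Why: Saponification (acyl-oxygen hydrolysis) of two hindered salicylate-type esters needs strong alkali, which the MOM ether, the benzofuran and the geranyl chain tolerate at this temperature, and any acid that already loses CO2 here converges on 17 in the next step.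

Step 10
Reactants: 16 4-[7-geranyl-6-(methoxymethoxy)-1-benzofuran-2-yl]-2,6-dihydroxybenzene-1,3-dicarboxylic acid
Product: 17 5-[7-geranyl-6-(methoxymethoxy)-1-benzofuran-2-yl]benzene-1,3-diol
Conditions: DMF–pyridine (10:1), 125 °C, Ar
Reagents that add atoms: none
Why: Thermal protodecarboxylation of resorcylic acids, in which each carboxyl sits ortho or para to hydroxyl groups so that ipso-protonation through the keto tautomer and loss of CO2 are easy, while pyridine buffers the strongly acidic 2,6-dihydroxybenzoic acid unit and so protects the acetal and the geranyl chain.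

Step 11
Reactants: 17 5-[7-geranyl-6-(methoxymethoxy)-1-benzofuran-2-yl]benzene-1,3-diol
Product: 18 5-(7-geranyl-6-hydroxy-1-benzofuran-2-yl)benzene-1,3-diol (Mulberrofuran l)
Conditions: cat conc HCl, MeOH, rt → 40 °C
Reagents that add atoms: none
Why: Acid-catalysed transacetalisation of the aryl MOM ether with methanol, for which dilute acid near room temperature suffices while it should be too weak to protonate the trisubstituted alkenes, so ring closure of the C6 hydroxyl onto the geranyl chain is avoided if the reaction is stopped at full conversion.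

**Compound list**
1 | 2,4-dihydroxybenzaldehyde | O=Cc1ccc(O)cc1O | starting material
2 | geranyl bromide, (2E)-1-bromo-3,7-dimethylocta-2,6-diene | CC(C)=CCC/C(C)=C/CBr | starting material
3 | 3-geranyl-2,4-dihydroxybenzaldehyde | O=Cc1ccc(O)c(C/C=C(\C)CCC=C(C)C)c1O | intermediate
4 | 3-geranyl-2-hydroxy-4-(methoxymethoxy)benzaldehyde | O=Cc1ccc(OCOC)c(C/C=C(\C)CCC=C(C)C)c1O | intermediate
5 | ethyl bromoacetate | CCOC(=O)CBr | starting material
6 | ethyl 2-[2-formyl-6-geranyl-5-(methoxymethoxy)phenoxy]acetate | CCOC(=O)COc1c(C=O)ccc(OCOC)c1C/C=C(\C)CCC=C(C)C | intermediate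
7 | ethyl 7-geranyl-6-(methoxymethoxy)-1-benzofuran-2-carboxylate | CCOC(=O)c1cc2ccc(OCOC)c(C/C=C(\C)CCC=C(C)C)c2o1 | intermediate
8 | [7-geranyl-6-(methoxymethoxy)-1-benzofuran-2-yl]methanol | OCc1cc2ccc(OCOC)c(C/C=C(\C)CCC=C(C)C)c2o1 | intermediate
9 | 7-geranyl-6-(methoxymethoxy)-1-benzofuran-2-carbaldehyde | O=Cc1cc2ccc(OCOC)c(C/C=C(\C)CCC=C(C)C)c2o1 | intermediate
10 | 2-(2,2-dibromoethenyl)-7-geranyl-6-(methoxymethoxy)-1-benzofuran | BrC(Br)=Cc1cc2ccc(OCOC)c(C/C=C(\C)CCC=C(C)C)c2o1 | intermediate
11 | lithium [7-geranyl-6-(methoxymethoxy)-1-benzofuran-2-yl]acetylide | [Li]C#Cc1cc2ccc(OCOC)c(C/C=C(\C)CCC=C(C)C)c2o1 | intermediate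
12 | methyl 3-[7-geranyl-6-(methoxymethoxy)-1-benzofuran-2-yl]prop-2-ynoate | COC(=O)C#Cc1cc2ccc(OCOC)c(C/C=C(\C)CCC=C(C)C)c2o1 | intermediate
13 | dimethyl 3-oxopentanedioate | COC(=O)CC(=O)CC(=O)OC | starting material
14 | trimethyl (1E)-2-[7-geranyl-6-(methoxymethoxy)-1-benzofuran-2-yl]-4-oxopent-1-ene-1,3,5-tricarboxylate (present as its sodium enolate, C3 configurationally labile) | COC(=O)/C=C(\C(C(=O)OC)C(=O)CC(=O)OC)c1cc2ccc(OCOC)c(C/C=C(\C)CCC=C(C)C)c2o1 | intermediate
15 | dimethyl 4-[7-geranyl-6-(methoxymethoxy)-1-benzofuran-2-yl]-2,6-dihydroxybenzene-1,3-dicarboxylate | COC(=O)c1c(O)c(C(=O)OC)c(O)cc1-c1cc2ccc(OCOC)c(C/C=C(\C)CCC=C(C)C)c2o1 | intermediate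
16 | 4-[7-geranyl-6-(methoxymethoxy)-1-benzofuran-2-yl]-2,6-dihydroxybenzene-1,3-dicarboxylic acid | OC(=O)c1c(O)c(C(=O)O)c(O)cc1-c1cc2ccc(OCOC)c(C/C=C(\C)CCC=C(C)C)c2o1 | intermediate
17 | 5-[7-geranyl-6-(methoxymethoxy)-1-benzofuran-2-yl]benzene-1,3-diol | COCOc1ccc2cc(-c3cc(O)cc(O)c3)oc2c1C/C=C(\C)CCC=C(C)C | intermediate
18 | Mulberrofuran l, 5-(7-geranyl-6-hydroxy-1-benzofuran-2-yl)benzene-1,3-diol | CC(C)=CCC/C(C)=C/Cc1c(O)ccc2cc(-c3cc(O)cc(O)c3)oc12 | target

**Total step count:** 11. **Longest linear sequence:** 11 steps (1 → 18).

**Steps most likely to fail**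

(1) Step 8. The benzofuranyl donor lowers the electrophilicity of the alkynoate. Conjugate addition may then become slow enough for self-condensation of the oxoglutarate enolate, or lactonisation through the enol oxygen, to overtake the Dieckmann closure.

The fallback sets out from 12 and builds ring C by a [4+2] cycloaddition instead of an anionic cascade. Compound 12 is heated with 1-methoxy-1,3-bis(trimethylsilyloxy)buta-1,3-diene in xylene at 140 °C in a sealed tube (Diels–Alder reaction). The nucleophilic CH2 terminus of the diene bonds to the alkyne carbon that bears the benzofuran. Loss of methanol and desilylation on work-up should give methyl 2-[7-geranyl-6-(methoxymethoxy)-1-benzofuran-2-yl]-4,6-dihydroxybenzoate F1. Saponification as in step 9 gives 2-[7-geranyl-6-(methoxymethoxy)-1-benzofuran-2-yl]-4,6-dihydroxybenzoic acid F2. Heating as in step 10 brings the fallback back to the route at 17.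

(2) Step 1. O-alkylation, attack at C5 and double alkylation compete with attack at C3, which erodes throughput and burdens the separation.

The fallback sets out from 2 and fixes the regiochemistry by directed metalation.
- Resorcinol is converted with MOMCl and i-Pr2NEt into 1,3-bis(methoxymethoxy)benzene F3.
- n-BuLi (THF, 0 °C) lithiates F3 only between the two acetal oxygens to give 2-lithio-1,3-bis(methoxymethoxy)benzene F4.
- Alkylation of F4 with 2 gives 2-geranyl-1,3-bis(methoxymethoxy)benzene F5.
- Methanolic HCl as in step 11 frees 2-geranylbenzene-1,3-diol F6.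
- Ortho-formylation of F6 with MgCl2, Et3N and paraformaldehyde in MeCN (Casnati–Skattebøl reaction) brings the fallback back to the route at 3. The two open ortho positions of F6 are equivalent, so only one product is possible.

(3) Step 11. The acid may protonate the C2''=C3'' alkene before acetal cleavage is complete. The freed C6 hydroxyl would then close onto the chain, or the chain would be hydrated.

The fallback sets out from 17 and exchanges the protecting group under proton-free, buffered conditions. TMSOTf and 2,2'-bipyridyl in MeCN (0 °C → rt) should convert the aryl MOM ether and the two free phenols into 2-[3,5-bis(trimethylsilyloxy)phenyl]-7-geranyl-6-(trimethylsilyloxy)-1-benzofuran F7. Addition of water then hydrolyses the silyl ethers at neutral pH, and the fallback comes back to the route at 18.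

**Further compounds**
F1 | step 8 | methyl 2-[7-geranyl-6-(methoxymethoxy)-1-benzofuran-2-yl]-4,6-dihydroxybenzoate | COC(=O)c1c(O)cc(O)cc1-c1cc2ccc(OCOC)c(C/C=C(\C)CCC=C(C)C)c2o1
F2 | step 8 | 2-[7-geranyl-6-(methoxymethoxy)-1-benzofuran-2-yl]-4,6-dihydroxybenzoic acid | OC(=O)c1c(O)cc(O)cc1-c1cc2ccc(OCOC)c(C/C=C(\C)CCC=C(C)C)c2o1
F3 | step 1 | 1,3-bis(methoxymethoxy)benzene | COCOc1cccc(OCOC)c1
F4 | step 1 | 2-lithio-1,3-bis(methoxymethoxy)benzene | [Li]c1c(OCOC)cccc1OCOC
F5 | step 1 | 2-geranyl-1,3-bis(methoxymethoxy)benzene | COCOc1cccc(OCOC)c1C/C=C(\C)CCC=C(C)C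
F6 | step 1 | 2-geranylbenzene-1,3-diol | Oc1cccc(O)c1C/C=C(\C)CCC=C(C)C
F7 | step 11 | 2-[3,5-bis(trimethylsilyloxy)phenyl]-7-geranyl-6-(trimethylsilyloxy)-1-benzofuran | C[Si](C)(C)Oc1cc(O[Si](C)(C)C)cc(-c2cc3ccc(O[Si](C)(C)C)c(C/C=C(\C)CCC=C(C)C)c3o2)c1
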